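The route rests on opening the 19-membered ansa-lactam ring (N, C1–C15, C16, C21, C20) at C4–C5: the cis C4=C5 alkene, which is conjugated with the Z C2=C3 alkene, is carried as a C4≡C5 alkyne. Ring-closing alkyne metathesis of a seco anilide with two methyl-capped alkynes forms this bond and the macrocycle in one operation, with no alkene geometry at stake; syn semi-reduction then gives 4Z. The precursor is the stereodefined C5–C15 chain (seven stereocentres, Z C8=C9, C7 silyl ether) on a dimethyl-protected aminohydroquinone, N-acylated with (Z)-2-methylhex-2-en-4-ynoic acid; the phenols are released last by oxidative demethylation and reduction.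

Key step: step 27

Assumption: 1 is taken as a catalogue compound (otherwise HNO3/AcOH nitration of 2-hydroxy-5-methoxybenzaldehyde supplies it), and both phenols are carried as methyl ethers, because an aryl silyl ether ortho to a nitro group would not survive K2CO3/MeOH.

Step 1
Reactants: 1 2-hydroxy-5-methoxy-3-nitrobenzaldehyde
Product: 2 2,5-dimethoxy-3-nitrobenzaldehyde
Conditions: MeI, K2CO3, DMF, 40 °C
Reagents that add atoms: iodomethane (CI)
Why: Williamson O-methylation of the acidic ortho-nitrophenol gives the dimethyl hydroquinone ether, a phenol protection that is inert to the bases, hydrides and oxidants used later and leaves the future amino group unhindered.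

Step 2
Reactants: 2 2,5-dimethoxy-3-nitrobenzaldehyde; 3 (Z)-but-2-ene
Product: 4 (1R,2S)-1-(2,5-dimethoxy-3-nitrophenyl)-2-methylbut-3-en-1-ol
Conditions: 3, KOt-Bu, n-BuLi, THF, −78 → −45 °C; (+)-Ipc2BOMe, −78 °C; BF3·OEt2; then 2, −78 °C; NaOH, H2O2, 0 °C → rt
Reagents that add atoms: none
Why: Brown (Z)-crotylboration proceeds through a closed chair transition state in which the Z-crotyl geometry translates into the 14,15-syn relationship and the (+)-isopinocampheyl ligands direct attack to the Re face of the aryl aldehyde, setting C15 as R and C14 as S.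

Step 3
Reactants: 4 (1R,2S)-1-(2,5-dimethoxy-3-nitrophenyl)-2-methylbut-3-en-1-ol
Product: 5 1-[(1R,2S)-1-methoxy-2-methylbut-3-en-1-yl]-2,5-dimethoxy-3-nitrobenzene
Conditions: NaH, MeI, THF, 0 °C → rt
Reagents that add atoms: iodomethane (CI)
Why: Williamson etherification of the sodium alkoxide with iodomethane installs the C15 methyl ether; no stereocentre is touched and the nitroarene carries no leaving group that the alkoxide could displace.

Step 4
Reactants: 5 1-[(1R,2S)-1-methoxy-2-methylbut-3-en-1-yl]-2,5-dimethoxy-3-nitrobenzene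
Product: 7 (3S,4R)-4-(2,5-dimethoxy-3-nitrophenyl)-4-methoxy-3-methylbutan-1-ol, via B-alkyl-9-BBN adduct 6 (not isolated)
Conditions: 9-BBN, THF, 0 °C → rt; then NaOH, H2O2, 0 °C
Reagents that add atoms: hydrogen peroxide (OO)
Why: Anti-Markovnikov hydroboration of the monosubstituted alkene with the bulky 9-BBN followed by oxidation of the carbon–boron bond with retention delivers the primary C12 alcohol and leaves C13 as the methylene group.

Step 5
Reactants: 7 (3S,4R)-4-(2,5-dimethoxy-3-nitrophenyl)-4-methoxy-3-methylbutan-1-ol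
Product: 8 (3S,4R)-4-(2,5-dimethoxy-3-nitrophenyl)-4-methoxy-3-methylbutanal
Conditions: Dess–Martin periodinane, NaHCO3, CH2Cl2, rt
Reagents that add atoms: none
Why: Dess–Martin oxidation converts the primary alcohol into the aldehyde under buffered, non-epimerising conditions (C14 is β to the carbonyl and not at risk).

Step 6
Reactants: 8 (3S,4R)-4-(2,5-dimethoxy-3-nitrophenyl)-4-methoxy-3-methylbutanal; 9 hex-1-yne
Product: 10 (1R,2S,4S,5E)-1-(2,5-dimethoxy-3-nitrophenyl)-1-methoxy-2-methyldec-5-en-4-ol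
Conditions: 9, Cy2BH (from BH3·SMe2 and cyclohexene), toluene, 0 °C → rt; Et2Zn, −78 °C; (+)-MIB (5 mol %); then 8, −20 → 0 °C; aq NH4Cl
Reagents that add atoms: none
Why: Catalytic asymmetric alkenylzinc addition (hydroboration of 9, boron-to-zinc transmetalation, amino-alcohol-ligated zinc catalyst) is a known route to (E)-allylic alcohols, and the (+)-MIB enantiomer is chosen to deliver the alkenyl group to the Re face of the aldehyde so that C12 becomes S, the hexenyl alkene serving only as a masked formyl group.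

Step 7
Reactants: 10 (1R,2S,4S,5E)-1-(2,5-dimethoxy-3-nitrophenyl)-1-methoxy-2-methyldec-5-en-4-ol
Product: 11 1-[(1R,2S,4S,5E)-1,4-dimethoxy-2-methyldec-5-en-1-yl]-2,5-dimethoxy-3-nitrobenzene
Conditions: NaH, MeI, THF, 0 °C → rt
Reagents that add atoms: iodomethane (CI)
Why: Williamson etherification of the allylic alkoxide with iodomethane fixes the C12 methoxy group before the alkene is cleaved.

Step 8
Reactants: 11 1-[(1R,2S,4S,5E)-1,4-dimethoxy-2-methyldec-5-en-1-yl]-2,5-dimethoxy-3-nitrobenzene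
Product: 13 (2S,4S,5R)-5-(2,5-dimethoxy-3-nitrophenyl)-2,5-dimethoxy-4-methylpentanal, via ozonide 12 (not isolated)
Conditions: O3, CH2Cl2, −78 °C; then PPh3, −78 °C → rt
Reagents that add atoms: ozone ([O-][O+]=O)
Why: Ozonolysis with reductive work-up cleaves the only alkene to reveal the C11 aldehyde, the deactivated nitroarene being inert to ozone, and the α-methoxy aldehyde is used crude to keep C12 intact.

Step 9
Reactants: 13 (2S,4S,5R)-5-(2,5-dimethoxy-3-nitrophenyl)-2,5-dimethoxy-4-methylpentanal; 3 (Z)-but-2-ene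
Product: 14 (3S,4R,5S,7S,8R)-8-(2,5-dimethoxy-3-nitrophenyl)-5,8-dimethoxy-3,7-dimethyloct-1-en-4-ol
Conditions: 3, KOt-Bu, n-BuLi, THF, −78 → −45 °C; (+)-Ipc2BOMe, −78 °C; BF3·OEt2; then 13, −78 °C; NaOH, H2O2, 0 °C → rt
Reagents that add atoms: none
Why: A second Brown (Z)-crotylboration sets C10 (S) and C11 (R): the Z-crotyl unit gives the 10,11-syn relationship through the chair transition state, and the Re-face preference of the (+)-isopinocampheyl reagent coincides with the Felkin–Anh/Cornforth preference of the α-methoxy aldehyde for the 11,12-anti product, a matched pairing.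

Step 10
Reactants: 14 (3S,4R,5S,7S,8R)-8-(2,5-dimethoxy-3-nitrophenyl)-5,8-dimethoxy-3,7-dimethyloct-1-en-4-ol
Product: 15 1-[(1R,2S,4S,5R,6S)-1,4,5-trimethoxy-2,6-dimethyloct-7-en-1-yl]-2,5-dimethoxy-3-nitrobenzene
Conditions: NaH, MeI, THF, 0 °C → rt
Reagents that add atoms: iodomethane (CI)
Why: Williamson etherification installs the C11 methyl ether under conditions that cannot epimerise the neighbouring ether-bearing centres.

Step 11
Reactants: 15 1-[(1R,2S,4S,5R,6S)-1,4,5-trimethoxy-2,6-dimethyloct-7-en-1-yl]-2,5-dimethoxy-3-nitrobenzene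
Product: 17 (2R,3R,4S,6S,7R)-7-(2,5-dimethoxy-3-nitrophenyl)-3,4,7-trimethoxy-2,6-dimethylheptanal, via ozonide 16 (not isolated)
Conditions: O3, CH2Cl2, −78 °C; then PPh3, −78 °C → rt
Reagents that add atoms: ozone ([O-][O+]=O)
Why: Ozonolysis with reductive work-up turns the terminal vinyl group into the C9 aldehyde, which is carried on crude at low temperature to avoid epimerisation at C10 or β-elimination of methanol.

Step 12
Reactants: 17 (2R,3R,4S,6S,7R)-7-(2,5-dimethoxy-3-nitrophenyl)-3,4,7-trimethoxy-2,6-dimethylheptanal; 18 ethyl 2-[bis(2,2,2-trifluoroethoxy)phosphoryl]propanoate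
Product: 19 ethyl (2Z,4S,5R,6S,8S,9R)-9-(2,5-dimethoxy-3-nitrophenyl)-5,6,9-trimethoxy-2,4,8-trimethylnon-2-enoate
Conditions: 18, KN(SiMe3)2, 18-crown-6, THF, −78 °C; then 17, −78 °C
Reagents that add atoms: none
Why: Still–Gennari olefination with the bis(trifluoroethyl) phosphonate under dissociating conditions (potassium counter-ion sequestered by the crown ether) is kinetically Z-selective and places C7 and C10 cis across the new trisubstituted C8=C9 bond.

Step 13
Reactants: 19 ethyl (2Z,4S,5R,6S,8S,9R)-9-(2,5-dimethoxy-3-nitrophenyl)-5,6,9-trimethoxy-2,4,8-trimethylnon-2-enoate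
Product: 20 (2Z,4S,5R,6S,8S,9R)-9-(2,5-dimethoxy-3-nitrophenyl)-5,6,9-trimethoxy-2,4,8-trimethylnon-2-en-1-ol
Conditions: i-Bu2AlH, CH2Cl2, −78 °C
Reagents that add atoms: none
Why: Ester reduction with i-Bu2AlH at −78 °C gives the (Z)-allylic alcohol without touching the alkene geometry or, at this temperature, the nitro group.

Step 14
Reactants: 20 (2Z,4S,5R,6S,8S,9R)-9-(2,5-dimethoxy-3-nitrophenyl)-5,6,9-trimethoxy-2,4,8-trimethylnon-2-en-1-ol
Product: 21 (2Z,4S,5R,6S,8S,9R)-9-(2,5-dimethoxy-3-nitrophenyl)-5,6,9-trimethoxy-2,4,8-trimethylnon-2-enal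
Conditions: MnO2, CH2Cl2, rt
Reagents that add atoms: none
Why: Allylic oxidation on the surface of MnO2 is neutral and stops at the aldehyde, giving the (Z)-enal without acid or base that could isomerise it to the E isomer.

Step 15
Reactants: 22 (R)-4-benzyloxazolidin-2-one; 23 methoxyacetyl chloride
Product: 24 (R)-4-benzyl-3-(methoxyacetyl)oxazolidin-2-one
Conditions: n-BuLi, THF, −78 °C; then 23, −78 → 0 °C
Reagents that add atoms: none
Why: N-Acylation of the lithiated oxazolidinone with the acid chloride gives the glycolate imide needed for the auxiliary-controlled aldol reaction.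

Step 16
Reactants: 21 (2Z,4S,5R,6S,8S,9R)-9-(2,5-dimethoxy-3-nitrophenyl)-5,6,9-trimethoxy-2,4,8-trimethylnon-2-enal; 24 (R)-4-benzyl-3-(methoxyacetyl)oxazolidin-2-one
Product: 25 (4R)-4-benzyl-3-[(2R,3S,4Z,6S,7R,8S,10S,11R)-11-(2,5-dimethoxy-3-nitrophenyl)-3-hydroxy-2,7,8,11-tetramethoxy-4,6,10-trimethylundec-4-enoyl]oxazolidin-2-one
Conditions: 24, Bu2BOTf, Et3N, CH2Cl2, −78 → 0 °C; then 21, −78 → 0 °C; H2O2, MeOH, pH 7 buffer
Reagents that add atoms: none
Why: Evans syn-aldol reaction of the (Z)-dibutylboron enolate of 24 through a closed chair transition state gives the 6,7-syn adduct, the (R)-benzyl auxiliary shielding one enolate face so that the imide is formed as 2R,3S, which corresponds to 6S,7S of the target.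

Step 17
Reactants: 25 the aldol adduct
Product: 26 (4R)-4-benzyl-3-[(2R,3S,4Z,6S,7R,8S,10S,11R)-11-(2,5-dimethoxy-3-nitrophenyl)-2,7,8,11-tetramethoxy-4,6,10-trimethyl-3-(triethylsilyloxy)undec-4-enoyl]oxazolidin-2-one
Conditions: Et3SiOTf, 2,6-lutidine, CH2Cl2, −78 → 0 °C
Reagents that add atoms: triethylsilyl trifluoromethanesulfonate (CC[Si](CC)(CC)OS(=O)(=O)C(F)(F)F)
Why: Silylation with the silyl triflate and a hindered pyridine base protects the C7 hydroxyl as a triethylsilyl ether that survives borohydride, mild base and metathesis and can later be removed without touching the allylic ethers.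

Step 18
Reactants: 26 the silylated imide
Product: 27 (2S,3S,4Z,6S,7R,8S,10S,11R)-11-(2,5-dimethoxy-3-nitrophenyl)-2,7,8,11-tetramethoxy-4,6,10-trimethyl-3-(triethylsilyloxy)undec-4-en-1-ol
Conditions: LiBH4, MeOH, THF, 0 °C
Reagents that add atoms: none
Why: Reductive cleavage of the N-acyl oxazolidinone with LiBH4 gives the primary C5 alcohol and returns the auxiliary, with no enolisation and hence no erosion at C6.

Step 19
Reactants: 27 the C5 alcohol
Product: 28 (2R,3S,4Z,6S,7R,8S,10S,11R)-11-(2,5-dimethoxy-3-nitrophenyl)-2,7,8,11-tetramethoxy-4,6,10-trimethyl-3-(triethylsilyloxy)undec-4-enal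
Conditions: Dess–Martin periodinane, NaHCO3, CH2Cl2, 0 °C → rt
Reagents that add atoms: none
Why: Dess–Martin oxidation under bicarbonate buffering gives the α-methoxy aldehyde, which is used at once to preserve the C6 configuration.

Step 20
Reactants: 28 the C5 aldehyde; 29 dimethyl (1-diazo-2-oxopropyl)phosphonate
Product: 30 triethyl{[(3S,4S,5Z,7S,8R,9S,11S,12R)-12-(2,5-dimethoxy-3-nitrophenyl)-3,8,9,12-tetramethoxy-5,7,11-trimethyldodec-5-en-1-yn-4-yl]oxy}silane
Conditions: 29, K2CO3, MeOH, 0 °C → rt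
Reagents that add atoms: none
Why: Ohira–Bestmann homologation (in situ dimethyl diazomethylphosphonate, Horner–Wadsworth–Emmons addition, loss of N2 and 1,2-hydride shift of the alkylidene carbene) converts the aldehyde into the terminal alkyne, C5 becoming the alkyne carbon attached to C6.

Step 21
Reactants: 30 the terminal alkyne
Product: 31 triethyl{[(4S,5S,6Z,8S,9R,10S,12S,13R)-13-(2,5-dimethoxy-3-nitrophenyl)-4,9,10,13-tetramethoxy-6,8,12-trimethyltridec-6-en-2-yn-5-yl]oxy}silane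
Conditions: LiN(SiMe3)2, THF, −78 °C; MeOTf, −78 → 0 °C
Reagents that add atoms: methyl trifluoromethanesulfonate (COS(=O)(=O)C(F)(F)F)
Why: Deprotonation of the terminal alkyne with the non-nucleophilic amide base and C-methylation of the acetylide with methyl triflate caps the alkyne for metathesis at a stage where no N–H is present.

Step 22
Reactants: 31 the nitroarene methyl alkyne
Product: 32 2,5-dimethoxy-3-[(1R,2S,4S,5R,6S,7Z,9S,10S)-1,4,5,10-tetramethoxy-2,6,8-trimethyl-9-(triethylsilyloxy)tridec-7-en-11-yn-1-yl]aniline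
Conditions: Zn dust, NH4Cl, EtOH/H2O, rt → 40 °C
Reagents that add atoms: none
Why: Dissolving-metal reduction with zinc and ammonium chloride reduces the aryl nitro group chemoselectively to the aniline in the presence of the internal alkyne, the Z-alkene and the silyl ether.

Step 23
Reactants: 33 prop-2-yn-1-ol
Product: 35 (Z)-3-iodo-2-methylprop-2-en-1-ol, via alkenylmagnesium bromide 34 (not isolated)
Conditions: MeMgBr, CuI (10 mol %), THF/Et2O, −10 °C → rt; then I2, −78 → 0 °C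
Reagents that add atoms: methylmagnesium bromide (C[Mg]Br); iodine (II)
Why: Copper-catalysed carbomagnesiation of the propargylic magnesium alkoxide adds methyl to C2 and magnesium to C3 anti across the alkyne within an oxygen-chelated five-membered ring, and iodinolysis with retention gives the (Z)-iodoalkene.

Step 24
Reactants: 35 (Z)-3-iodo-2-methylprop-2-en-1-ol; 36 propyne
Product: 37 (Z)-2-methylhex-2-en-4-yn-1-ol
Conditions: PdCl2(PPh3)2 (3 mol %), CuI (5 mol %), i-Pr2NH, THF, rt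
Reagents that add atoms: none
Why: Sonogashira coupling of the vinyl iodide with propyne proceeds with retention of alkene geometry and on the free alcohol avoids the lactonisation that a Z-iodoacrylic acid would undergo.

Step 25
Reactants: 37 (Z)-2-methylhex-2-en-4-yn-1-ol
Product: 39 (Z)-2-methylhex-2-en-4-ynoic acid, via enynal 38 (not isolated)
Conditions: MnO2, CH2Cl2, rt; then NaClO2, NaH2PO4, 2-methylbut-2-ene, t-BuOH/H2O, 0 °C → rt
Reagents that add atoms: sodium chlorite ([Na+].[O-]Cl=O)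
Why: Allylic oxidation with MnO2 followed without isolation of the volatile enynal by Pinnick oxidation (chlorous acid, hypochlorite scavenged by the alkene additive) gives the (Z)-enynoic acid without alkene isomerisation.

Step 26
Reactants: 39 (Z)-2-methylhex-2-en-4-ynoic acid; 32 the aniline
Product: 41 (2Z)-N-{2,5-dimethoxy-3-[(1R,2S,4S,5R,6S,7Z,9S,10S)-1,4,5,10-tetramethoxy-2,6,8-trimethyl-9-(triethylsilyloxy)tridec-7-en-11-yn-1-yl]phenyl}-2-methylhex-2-en-4-ynamide, via acid chloride 40 (not isolated)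
Conditions: 1-chloro-N,N,2-trimethylprop-1-en-1-amine, CH2Cl2, 0 °C → rt; then 32, pyridine, CH2Cl2, 0 °C → rt
Reagents that add atoms: none
Why: Acid chloride formation under neutral conditions with the α-chloroenamine and Schotten–Baumann-type N-acylation of the aniline give the anilide; the small ortho methoxy group leaves the amine accessible and the Z-enyne is never exposed to acid or transition metals that could trigger cyclisation.

Step 27
Reactants: 41 the seco bis(methyl alkyne) anilide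
Product: 42 macrocyclic 4,5-didehydro enyne lactam (19-membered ring; 2Z,8Z; C4≡C5; 7-OSiEt3; 18,21-di-OMe)
Conditions: Mo(≡CC6H4OMe-4)(OSiPh3)3 (15 mol %, released from its 1,10-phenanthroline adduct with MnCl2), powdered 5 Å MS, toluene (2 mM), 80 °C
Reagents that add atoms: none
Why: The molybdenum alkylidyne adds to one methyl-capped alkyne by [2+2] cycloaddition, the metallacyclobutadiene cycloreverts to a substrate-bound alkylidyne, and the same sequence on the second alkyne forms C4≡C5 and releases but-2-yne, whose capture by the 5 Å sieves drives the equilibrium. The closest known reaction type is ring-closing alkyne metathesis to macrocyclic 1,3-enynes with triarylsilanolate molybdenum alkylidynes. The one ring formed is the 19-membered lactam, closed end-to-end between C4 and C5 of the seco chain under high dilution. No stereocentre is created, and because the new bond is a triple bond no alkene geometry has to be controlled. The step needs chemoselectivity for the two alkynes over the Z C2=C3 and Z C8=C9 alkenes, which alkylidynes do not engage, and tolerance of the anilide N–H, ethers and silyl ether, secured by the silanolate ligand sphere and the absence of free OH or NH2 groups, while the two Z alkenes and the 1,2,3-trisubstituted arene pre-bend the chain towards closure.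

Step 28
Reactants: 42 the macrocyclic enyne lactam
Product: 43 (2Z,4Z,8Z)-dienamide macrolactam (7-OSiEt3; 18,21-di-OMe)
Conditions: Zn dust activated with Cu(OAc)2 and AgNO3, MeOH/H2O 1:1, 45 °C
Reagents that add atoms: none
Why: Boland-type semi-reduction with zinc activated by copper and silver delivers two hydrogens cis to the alkyne from the metal surface, and because this couple reduces only conjugation-activated alkynes and not alkenes, it stops at the (2Z,4Z)-dienamide.

Step 29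
Reactants: 43 the silylated dienamide macrolactam
Product: 44 7-hydroxy macrolactam (18,21-di-OMe)
Conditions: HF·pyridine, pyridine, THF, 0 °C
Reagents that add atoms: none
Why: Fluoride-mediated desilylation, buffered with pyridine, cleaves the triethylsilyl ether without ionising the allylic C6 and C7 oxygen substituents.

Step 30
Reactants: 44 the 7-hydroxy macrolactam
Product: 46 7-O-carbamoyl macrolactam (18,21-di-O-methyl ether of the target), via N-trichloroacetyl carbamate 45 (not isolated)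
Conditions: Cl3CC(O)NCO, CH2Cl2, 0 °C; then K2CO3, MeOH, 0 °C
Reagents that add atoms: trichloroacetyl isocyanate (O=C=NC(=O)C(Cl)(Cl)Cl)
Why: Addition of the C7 alcohol to the highly electrophilic acyl isocyanate and mild methanolysis of the trichloroacetyl group is the standard two-stage carbamoylation of hindered secondary alcohols, the anilide N–H being far less nucleophilic than the hydroxyl.

Step 31
Reactants: 46 the 7-O-carbamoyl dimethyl ether
Product: 48 target CNP0109452.1 (18,21-hydroquinone), via quinone 47 (not isolated)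
Conditions: (NH4)2Ce(NO3)6, MeCN/H2O, 0 °C; then aq Na2S2O4, EtOAc, rt, under argon
Reagents that add atoms: water (O)
Why: Oxidative demethylation of the para-dimethoxyarene with (NH4)2Ce(NO3)6 (radical cation, ipso attack of water, loss of methanol) gives the para-quinone, which dithionite reduces in the same work-up to the air-sensitive hydroquinone, so the phenols appear only in the last operation.

Compound list
1 | 2-hydroxy-5-methoxy-3-nitrobenzaldehyde | O=Cc1cc(OC)cc(c1O)[N+](=O)[O-] | starting material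
2 | 2,5-dimethoxy-3-nitrobenzaldehyde | O=Cc1cc(OC)cc(c1OC)[N+](=O)[O-] | intermediate
3 | (Z)-but-2-ene | C/C=C\C | starting material
4 | (1R,2S)-1-(2,5-dimethoxy-3-nitrophenyl)-2-methylbut-3-en-1-ol | C=C[C@H](C)[C@@H](O)c1cc(OC)cc(c1OC)[N+](=O)[O-] | intermediate
5 | 1-[(1R,2S)-1-methoxy-2-methylbut-3-en-1-yl]-2,5-dimethoxy-3-nitrobenzene | C=C[C@H](C)[C@@H](OC)c1cc(OC)cc(c1OC)[N+](=O)[O-] | intermediate
6 | 9-[(3S,4R)-4-(2,5-dimethoxy-3-nitrophenyl)-4-methoxy-3-methylbutyl]-9-borabicyclo[3.3.1]nonane | B1(CC[C@H](C)[C@@H](OC)c3cc(OC)cc(c3OC)[N+](=O)[O-])C2CCCC1CCC2 | intermediate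
7 | (3S,4R)-4-(2,5-dimethoxy-3-nitrophenyl)-4-methoxy-3-methylbutan-1-ol | OCC[C@H](C)[C@@H](OC)c1cc(OC)cc(c1OC)[N+](=O)[O-] | intermediate
8 | (3S,4R)-4-(2,5-dimethoxy-3-nitrophenyl)-4-methoxy-3-methylbutanal | O=CC[C@H](C)[C@@H](OC)c1cc(OC)cc(c1OC)[N+](=O)[O-] | intermediate
9 | hex-1-yne | CCCCC#C | starting material
10 | (1R,2S,4S,5E)-1-(2,5-dimethoxy-3-nitrophenyl)-1-methoxy-2-methyldec-5-en-4-ol | CCCC/C=C/[C@@H](O)C[C@H](C)[C@@H](OC)c1cc(OC)cc(c1OC)[N+](=O)[O-] | intermediate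
11 | 1-[(1R,2S,4S,5E)-1,4-dimethoxy-2-methyldec-5-en-1-yl]-2,5-dimethoxy-3-nitrobenzene | CCCC/C=C/[C@@H](OC)C[C@H](C)[C@@H](OC)c1cc(OC)cc(c1OC)[N+](=O)[O-] | intermediate
12 | 1,2,4-trioxolane (secondary ozonide) formed from the C5=C6 alkene of 11; ring carbons unassigned | CCCCC1OC(OO1)[C@@H](OC)C[C@H](C)[C@@H](OC)c1cc(OC)cc(c1OC)[N+](=O)[O-] | intermediate
13 | (2S,4S,5R)-5-(2,5-dimethoxy-3-nitrophenyl)-2,5-dimethoxy-4-methylpentanal | O=C[C@@H](OC)C[C@H](C)[C@@H](OC)c1cc(OC)cc(c1OC)[N+](=O)[O-] | intermediate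
14 | (3S,4R,5S,7S,8R)-8-(2,5-dimethoxy-3-nitrophenyl)-5,8-dimethoxy-3,7-dimethyloct-1-en-4-ol | C=C[C@H](C)[C@@H](O)[C@@H](OC)C[C@H](C)[C@@H](OC)c1cc(OC)cc(c1OC)[N+](=O)[O-] | intermediate
15 | 1-[(1R,2S,4S,5R,6S)-1,4,5-trimethoxy-2,6-dimethyloct-7-en-1-yl]-2,5-dimethoxy-3-nitrobenzene | C=C[C@H](C)[C@@H](OC)[C@@H](OC)C[C@H](C)[C@@H](OC)c1cc(OC)cc(c1OC)[N+](=O)[O-] | intermediate
16 | 1,2,4-trioxolane (secondary ozonide) formed from the vinyl group of 15; ring carbon unassigned | C1OC(OO1)[C@H](C)[C@@H](OC)[C@@H](OC)C[C@H](C)[C@@H](OC)c1cc(OC)cc(c1OC)[N+](=O)[O-] | intermediate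
17 | (2R,3R,4S,6S,7R)-7-(2,5-dimethoxy-3-nitrophenyl)-3,4,7-trimethoxy-2,6-dimethylheptanal | O=C[C@H](C)[C@@H](OC)[C@@H](OC)C[C@H](C)[C@@H](OC)c1cc(OC)cc(c1OC)[N+](=O)[O-] | intermediate
18 | ethyl 2-[bis(2,2,2-trifluoroethoxy)phosphoryl]propanoate | CCOC(=O)C(C)P(=O)(OCC(F)(F)F)OCC(F)(F)F | starting material
19 | ethyl (2Z,4S,5R,6S,8S,9R)-9-(2,5-dimethoxy-3-nitrophenyl)-5,6,9-trimethoxy-2,4,8-trimethylnon-2-enoate | CCOC(=O)/C(C)=C\[C@H](C)[C@@H](OC)[C@@H](OC)C[C@H](C)[C@@H](OC)c1cc(OC)cc(c1OC)[N+](=O)[O-] | intermediate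
20 | (2Z,4S,5R,6S,8S,9R)-9-(2,5-dimethoxy-3-nitrophenyl)-5,6,9-trimethoxy-2,4,8-trimethylnon-2-en-1-ol | OC/C(C)=C\[C@H](C)[C@@H](OC)[C@@H](OC)C[C@H](C)[C@@H](OC)c1cc(OC)cc(c1OC)[N+](=O)[O-] | intermediate
21 | (2Z,4S,5R,6S,8S,9R)-9-(2,5-dimethoxy-3-nitrophenyl)-5,6,9-trimethoxy-2,4,8-trimethylnon-2-enal | O=C/C(C)=C\[C@H](C)[C@@H](OC)[C@@H](OC)C[C@H](C)[C@@H](OC)c1cc(OC)cc(c1OC)[N+](=O)[O-] | intermediate
22 | (R)-4-benzyloxazolidin-2-one | O=C1N[C@H](Cc2ccccc2)CO1 | starting material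
23 | methoxyacetyl chloride | COCC(=O)Cl | starting material
24 | (R)-4-benzyl-3-(methoxyacetyl)oxazolidin-2-one | COCC(=O)N1[C@H](Cc2ccccc2)COC1=O | intermediate
25 | (4R)-4-benzyl-3-[(2R,3S,4Z,6S,7R,8S,10S,11R)-11-(2,5-dimethoxy-3-nitrophenyl)-3-hydroxy-2,7,8,11-tetramethoxy-4,6,10-trimethylundec-4-enoyl]oxazolidin-2-one | O=C1OC[C@@H](Cc2ccccc2)N1C(=O)[C@H](OC)[C@@H](O)/C(C)=C\[C@H](C)[C@@H](OC)[C@@H](OC)C[C@H](C)[C@@H](OC)c1cc(OC)cc(c1OC)[N+](=O)[O-] | intermediate
26 | 3-O-triethylsilyl ether of 25 | O=C1OC[C@@H](Cc2ccccc2)N1C(=O)[C@H](OC)[C@@H](O[Si](CC)(CC)CC)/C(C)=C\[C@H](C)[C@@H](OC)[C@@H](OC)C[C@H](C)[C@@H](OC)c1cc(OC)cc(c1OC)[N+](=O)[O-] | intermediate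
27 | (2S,3S,4Z,6S,7R,8S,10S,11R)-11-(2,5-dimethoxy-3-nitrophenyl)-2,7,8,11-tetramethoxy-4,6,10-trimethyl-3-(triethylsilyloxy)undec-4-en-1-ol | OC[C@H](OC)[C@@H](O[Si](CC)(CC)CC)/C(C)=C\[C@H](C)[C@@H](OC)[C@@H](OC)C[C@H](C)[C@@H](OC)c1cc(OC)cc(c1OC)[N+](=O)[O-] | intermediate
28 | (2R,3S,4Z,6S,7R,8S,10S,11R)-11-(2,5-dimethoxy-3-nitrophenyl)-2,7,8,11-tetramethoxy-4,6,10-trimethyl-3-(triethylsilyloxy)undec-4-enal | O=C[C@H](OC)[C@@H](O[Si](CC)(CC)CC)/C(C)=C\[C@H](C)[C@@H](OC)[C@@H](OC)C[C@H](C)[C@@H](OC)c1cc(OC)cc(c1OC)[N+](=O)[O-] | intermediate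
29 | dimethyl (1-diazo-2-oxopropyl)phosphonate | COP(=O)(OC)C(=[N+]=[N-])C(C)=O | starting material
30 | triethyl{[(3S,4S,5Z,7S,8R,9S,11S,12R)-12-(2,5-dimethoxy-3-nitrophenyl)-3,8,9,12-tetramethoxy-5,7,11-trimethyldodec-5-en-1-yn-4-yl]oxy}silane | C#C[C@H](OC)[C@@H](O[Si](CC)(CC)CC)/C(C)=C\[C@H](C)[C@@H](OC)[C@@H](OC)C[C@H](C)[C@@H](OC)c1cc(OC)cc(c1OC)[N+](=O)[O-] | intermediate
31 | triethyl{[(4S,5S,6Z,8S,9R,10S,12S,13R)-13-(2,5-dimethoxy-3-nitrophenyl)-4,9,10,13-tetramethoxy-6,8,12-trimethyltridec-6-en-2-yn-5-yl]oxy}silane | CC#C[C@H](OC)[C@@H](O[Si](CC)(CC)CC)/C(C)=C\[C@H](C)[C@@H](OC)[C@@H](OC)C[C@H](C)[C@@H](OC)c1cc(OC)cc(c1OC)[N+](=O)[O-] | intermediate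
32 | 2,5-dimethoxy-3-[(1R,2S,4S,5R,6S,7Z,9S,10S)-1,4,5,10-tetramethoxy-2,6,8-trimethyl-9-(triethylsilyloxy)tridec-7-en-11-yn-1-yl]aniline | CC#C[C@H](OC)[C@@H](O[Si](CC)(CC)CC)/C(C)=C\[C@H](C)[C@@H](OC)[C@@H](OC)C[C@H](C)[C@@H](OC)c1cc(OC)cc(N)c1OC | intermediate
33 | prop-2-yn-1-ol (propargyl alcohol) | C#CCO | starting material
34 | (Z)-[3-(bromomagnesiooxy)-2-methylprop-1-enyl]magnesium bromide | C/C(=C/[Mg]Br)CO[Mg]Br | intermediate
35 | (Z)-3-iodo-2-methylprop-2-en-1-ol | OC/C(C)=C\I | intermediate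
36 | propyne | CC#C | starting material
37 | (Z)-2-methylhex-2-en-4-yn-1-ol | OC/C(C)=C\C#CC | intermediate
38 | (Z)-2-methylhex-2-en-4-ynal | O=C/C(C)=C\C#CC | intermediate
39 | (Z)-2-methylhex-2-en-4-ynoic acid | OC(=O)/C(C)=C\C#CC | intermediate
40 | (Z)-2-methylhex-2-en-4-ynoyl chloride | O=C(Cl)/C(C)=C\C#CC | intermediate
41 | seco bis(methyl alkyne): (2Z)-N-{2,5-dimethoxy-3-[(1R,2S,4S,5R,6S,7Z,9S,10S)-1,4,5,10-tetramethoxy-2,6,8-trimethyl-9-(triethylsilyloxy)tridec-7-en-11-yn-1-yl]phenyl}-2-methylhex-2-en-4-ynamide | CC#C[C@H](OC)[C@@H](O[Si](CC)(CC)CC)/C(C)=C\[C@H](C)[C@@H](OC)[C@@H](OC)C[C@H](C)[C@@H](OC)c1cc(OC)cc(c1OC)NC(=O)/C(C)=C\C#CC | intermediate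
42 | macrocyclic enyne lactam: 19-membered ring N–C1…C15–C16–C21–C20; C4≡C5; 2Z,8Z; 6S,7S,10S,11R,12S,14S,15R; OMe at C6/C11/C12/C15/C18/C21; Me at C2/C8/C10/C14; OSiEt3 at C7 | CO[C@H]1[C@@H](OC)C[C@H](C)[C@@H](OC)c2cc(OC)cc(c2OC)NC(=O)/C(C)=C\C#C[C@H](OC)[C@@H](O[Si](CC)(CC)CC)/C(C)=C\[C@@H]1C | intermediate
43 | (2Z,4Z,8Z)-dienamide macrolactam; otherwise as 42 | CO[C@H]1[C@@H](OC)C[C@H](C)[C@@H](OC)c2cc(OC)cc(c2OC)NC(=O)/C(C)=C\C=C/[C@H](OC)[C@@H](O[Si](CC)(CC)CC)/C(C)=C\[C@@H]1C | intermediate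
44 | 7-hydroxy (2Z,4Z,8Z)-macrolactam; 18,21-di-OMe | CO[C@H]1[C@@H](OC)C[C@H](C)[C@@H](OC)c2cc(OC)cc(c2OC)NC(=O)/C(C)=C\C=C/[C@H](OC)[C@@H](O)/C(C)=C\[C@@H]1C | intermediate
45 | 7-O-(N-trichloroacetylcarbamoyl) macrolactam; 18,21-di-OMe | CO[C@H]1[C@@H](OC)C[C@H](C)[C@@H](OC)c2cc(OC)cc(c2OC)NC(=O)/C(C)=C\C=C/[C@H](OC)[C@@H](OC(=O)NC(=O)C(Cl)(Cl)Cl)/C(C)=C\[C@@H]1C | intermediate
46 | 7-O-carbamoyl macrolactam; 18,21-di-O-methyl ether of the target | CO[C@H]1[C@@H](OC)C[C@H](C)[C@@H](OC)c2cc(OC)cc(c2OC)NC(=O)/C(C)=C\C=C/[C@H](OC)[C@@H](OC(N)=O)/C(C)=C\[C@@H]1C | intermediate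
47 | 18,21-para-quinone of the target | CO[C@H]1[C@@H](OC)C[C@H](C)[C@@H](OC)C2=CC(=O)C=C(C2=O)NC(=O)/C(C)=C\C=C/[C@H](OC)[C@@H](OC(N)=O)/C(C)=C\[C@@H]1C | intermediate
48 | CNP0109452.1: (2Z,4Z,8Z;6S,7S,10S,11R,12S,14S,15R)-7-O-carbamoyl-6,11,12,15-tetramethoxy-2,8,10,14-tetramethyl ansa-lactam 18,21-hydroquinone | CO[C@H]1[C@@H](OC)C[C@H](C)[C@@H](OC)c2cc(O)cc(c2O)NC(=O)/C(C)=C\C=C/[C@H](OC)[C@@H](OC(N)=O)/C(C)=C\[C@@H]1C | target

Total step count: 31. Longest linear sequence: 27 (steps 1–14, 16–22, 26–31).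

Steps most likely to fail

Step 27. The alkylidyne may be held back as an unreactive chelate once it has exchanged onto the enyne terminus next to the anilide carbonyl, or the seco diyne may oligomerise faster than it closes. The fallback sets out from 30 and 35 and returns at 42; it closes the same ring at C3–C4 by an intramolecular Sonogashira coupling. Terminal alkyne 30 is reduced with Zn and NH4Cl to the aniline F1. Iodo alcohol 35 is oxidised with CrO3/H2SO4 in acetone to (Z)-3-iodo-2-methylprop-2-enoic acid F2, which 1-chloro-N,N,2-trimethylprop-1-en-1-amine converts into the acid chloride F3. Acylation of the aniline with it in the presence of pyridine should give the iodoacrylamide F4. Pd(PPh3)4, CuI and Et3N in THF at high dilution should then couple the vinyl iodide with the terminal alkyne, with retention of the Z geometry, to give 42.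

Step 6. Facial discrimination by the zinc catalyst may be eroded on this α-unbranched, enolisable aldehyde, and ethyl transfer or aldol self-condensation may compete. The fallback sets out from 5 and returns at 13; it sets C12 by an auxiliary-controlled glycolate alkylation. Ozonolysis of 5 with NaBH4 work-up gives the alcohol F5, and Tf2O with 2,6-lutidine gives the triflate F6. The sodium enolate of 24 (NaN(SiMe3)2, THF, −78 → −45 °C) should be alkylated on the face away from the benzyl group to give the 2S-methoxy imide F7. LiBH4 then cleaves the auxiliary to the alcohol F8, and Dess–Martin oxidation gives 13.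

Step 20. Basic methanol may epimerise C6 of the α-methoxy aldehyde or eliminate the C7 silyloxy group before the homologation takes place. The fallback sets out from 28 and returns at 31. CBr4 and PPh3 with 2,6-lutidine in CH2Cl2 at 0 °C convert 28 under non-basic conditions into the 1,1-dibromoalkene F9. DBU in MeCN eliminates HBr to the bromoalkyne F10, and Pd(PPh3)4-catalysed coupling with MeZnCl should give the methyl alkyne 31 directly.

Further compounds
F1 | step 27 | 2,5-dimethoxy-3-[(1R,2S,4S,5R,6S,7Z,9S,10S)-1,4,5,10-tetramethoxy-2,6,8-trimethyl-9-(triethylsilyloxy)dodec-7-en-11-yn-1-yl]aniline | C#C[C@H](OC)[C@@H](O[Si](CC)(CC)CC)/C(C)=C\[C@H](C)[C@@H](OC)[C@@H](OC)C[C@H](C)[C@@H](OC)c1cc(OC)cc(N)c1OC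
F2 | step 27 | (Z)-3-iodo-2-methylprop-2-enoic acid | OC(=O)/C(C)=C\I
F3 | step 27 | (Z)-3-iodo-2-methylprop-2-enoyl chloride | O=C(Cl)/C(C)=C\I
F4 | step 27 | (2Z)-N-{2,5-dimethoxy-3-[(1R,2S,4S,5R,6S,7Z,9S,10S)-1,4,5,10-tetramethoxy-2,6,8-trimethyl-9-(triethylsilyloxy)dodec-7-en-11-yn-1-yl]phenyl}-3-iodo-2-methylprop-2-enamide | C#C[C@H](OC)[C@@H](O[Si](CC)(CC)CC)/C(C)=C\[C@H](C)[C@@H](OC)[C@@H](OC)C[C@H](C)[C@@H](OC)c1cc(OC)cc(c1OC)NC(=O)/C(C)=C\I
F5 | step 6 | (2S,3R)-3-(2,5-dimethoxy-3-nitrophenyl)-3-methoxy-2-methylpropan-1-ol | OC[C@H](C)[C@@H](OC)c1cc(OC)cc(c1OC)[N+](=O)[O-]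
F6 | step 6 | (2S,3R)-3-(2,5-dimethoxy-3-nitrophenyl)-3-methoxy-2-methylpropyl trifluoromethanesulfonate | O=S(=O)(OC[C@H](C)[C@@H](OC)c1cc(OC)cc(c1OC)[N+](=O)[O-])C(F)(F)F
F7 | step 6 | (4R)-4-benzyl-3-[(2S,4S,5R)-5-(2,5-dimethoxy-3-nitrophenyl)-2,5-dimethoxy-4-methylpentanoyl]oxazolidin-2-one | O=C1OC[C@@H](Cc2ccccc2)N1C(=O)[C@@H](OC)C[C@H](C)[C@@H](OC)c1cc(OC)cc(c1OC)[N+](=O)[O-]
F8 | step 6 | (2S,4S,5R)-5-(2,5-dimethoxy-3-nitrophenyl)-2,5-dimethoxy-4-methylpentan-1-ol | OC[C@@H](OC)C[C@H](C)[C@@H](OC)c1cc(OC)cc(c1OC)[N+](=O)[O-]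
F9 | step 20 | triethyl{[(3S,4S,5Z,7S,8R,9S,11S,12R)-1,1-dibromo-12-(2,5-dimethoxy-3-nitrophenyl)-3,8,9,12-tetramethoxy-5,7,11-trimethyldodeca-1,5-dien-4-yl]oxy}silane | BrC(Br)=C[C@H](OC)[C@@H](O[Si](CC)(CC)CC)/C(C)=C\[C@H](C)[C@@H](OC)[C@@H](OC)C[C@H](C)[C@@H](OC)c1cc(OC)cc(c1OC)[N+](=O)[O-]
F10 | step 20 | triethyl{[(3S,4S,5Z,7S,8R,9S,11S,12R)-1-bromo-12-(2,5-dimethoxy-3-nitrophenyl)-3,8,9,12-tetramethoxy-5,7,11-trimethyldodec-5-en-1-yn-4-yl]oxy}silane | BrC#C[C@H](OC)[C@@H](O[Si](CC)(CC)CC)/C(C)=C\[C@H](C)[C@@H](OC)[C@@H](OC)C[C@H](C)[C@@H](OC)c1cc(OC)cc(c1OC)[N+](=O)[O-]
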